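**Retrosynthetic overview**
- Last step: a chlorine-abstraction radical cascade on a 3-chloro-3,7-diprenyl bicyclo[3.3.1]nonanetrione closes the seven-membered ring and the cyclopentane together and ends by hydrogen transfer.
- The bicyclo[3.3.1] core comes from a cationic C-alkylation (C8 to C1) of a dearomatized chloro-acylphloroglucinol, not from an Effenberger or Dieckmann annulation with bridgehead acylation.
- The monocycle is built on 2,4,6-trihydroxybenzophenone by chlorination and three C-alkylations (C10 side chain, geranyl, prenyl). One chlorine atom blocks C3, later makes it quaternary, and finally serves as the radical precursor.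
- The side-chain stereocentre (later C7) comes from Sharpless epoxidation of prenol and invertive cuprate opening.
- Ring order: aromatic six-membered ring (bought, dearomatized) → carbocycle of the bicyclo[3.3.1]nonane → seven-membered ring and cyclopentane in one step.

Assumption: the cinchonidinium catalyst in step 7 is taken to shield the face that gives the (6S) centre; if the opposite is found, its cinchoninium pseudo-enantiomer is used.

Ring locants C1–C9 in the text are those of the bicyclo[3.3.1]nonane made in step 9 (C1 benzoyl carbon, C3 chlorine carbon, C5 geranyl carbon, C7 side-chain stereocentre, C8 CMe2).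

**Route**

Step 1
Reactants: 1 3-methylbut-2-en-1-ol (prenol)
Product: 2 [(2S)-3,3-dimethyloxiran-2-yl]methanol
Conditions: Ti(OiPr)4 (5 mol %), L-(+)-diethyl tartrate (6 mol %), t-BuOOH (1.5 equiv), 4 Å MS, CH2Cl2, −20 °C
Reagents that add atoms: tert-butyl hydroperoxide, CC(C)(C)OO
Why: Sharpless asymmetric epoxidation of a primary allylic alcohol; the L-(+)-tartrate titanium complex delivers oxygen to the face that gives the 2S epoxide, which fixes the later C7 centre.

Step 2
Reactants: 2 [(2S)-3,3-dimethyloxiran-2-yl]methanol; 3 allylmagnesium bromide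
Product: 4 (2R)-3-methyl-2-(prop-2-en-1-yl)butane-1,3-diol
Conditions: 3 (2.5 equiv), CuI (10 mol %), THF, −40 → 0 °C; H2O
Reagents that add atoms: none
Why: copper-catalysed SN2 opening of a 2,3-epoxy alcohol; the cuprate attacks C2 because C3 is fully substituted, and inversion at C2 turns the 2S epoxide into the 2R 1,3-diol.

Step 3
Reactants: 4 (2R)-3-methyl-2-(prop-2-en-1-yl)butane-1,3-diol; 5 2-methylbut-2-ene
Product: 6 (2R)-3-methyl-2-(3-methylbut-2-en-1-yl)butane-1,3-diol
Conditions: second-generation Grubbs catalyst RuCl2(=CHPh)(H2IMes)(PCy3) (3 mol %), 5 (20 equiv), CH2Cl2, 40 °C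
Reagents that add atoms: none
Why: olefin cross-metathesis of the terminal allyl group with excess trisubstituted alkene gives the prenyl group and volatile propene; the stereocentre is untouched.

Step 4
Reactants: 6 (2R)-3-methyl-2-(3-methylbut-2-en-1-yl)butane-1,3-diol
Product: 8 (2R)-3-methyl-2-(3-methylbut-2-en-1-yl)-3-[(trimethylsilyl)oxy]butan-1-ol, via bis-silyl ether 7 (not isolated)
Conditions: Me3SiCl (2.3 equiv), imidazole (2.5 equiv), CH2Cl2, 0 °C; then K2CO3 (0.1 equiv), MeOH, −10 °C
Reagents that add atoms: chlorotrimethylsilane, C[Si](C)(C)Cl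
Why: silyl protection followed by selective methanolysis; the unhindered primary silyl ether is cleaved much faster than the tertiary one, so the tertiary oxygen stays masked and the primary alcohol is free.

Step 5
Reactants: 9 (2,4,6-trihydroxyphenyl)(phenyl)methanone
Product: 10 (3-chloro-2,4,6-trihydroxyphenyl)(phenyl)methanone
Conditions: N-chlorosuccinimide (1.0 equiv), MeCN, −20 °C → rt
Reagents that add atoms: N-chlorosuccinimide, O=C1CCC(=O)N1Cl
Why: electrophilic aromatic chlorination of the strongly activated phloroglucinol ring; one equivalent at low temperature stops at the monochloride and leaves exactly one ring CH.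

Step 6
Reactants: 10 (3-chloro-2,4,6-trihydroxyphenyl)(phenyl)methanone; 8 (2R)-3-methyl-2-(3-methylbut-2-en-1-yl)-3-[(trimethylsilyl)oxy]butan-1-ol
Product: 12 {3-chloro-2,4,6-trihydroxy-5-[(2R)-3-methyl-2-(3-methylbut-2-en-1-yl)-3-[(trimethylsilyl)oxy]butyl]phenyl}(phenyl)methanone, via primary triflate 11 (not isolated)
Conditions: 8, Tf2O, 2,6-lutidine, CH2Cl2, −78 °C; then 10, LiN(SiMe3)2 (3.0 equiv), THF, −78 → 0 °C
Reagents that add atoms: none
Why: SN2 C-alkylation of the lithium phenoxide (a vinylogous tricarbonyl carbanion) by the primary triflate at the only unsubstituted ring carbon, tight lithium ion pairing in THF favouring carbon over oxygen; the side-chain stereocentre is not involved.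

Step 7
Reactants: 12 {3-chloro-2,4,6-trihydroxy-5-[(2R)-3-methyl-2-(3-methylbut-2-en-1-yl)-3-[(trimethylsilyl)oxy]butyl]phenyl}(phenyl)methanone; 13 geranyl bromide
Product: 14 (6S)-4-benzoyl-2-chloro-6-[(2E)-3,7-dimethylocta-2,6-dien-1-yl]-3,5-dihydroxy-6-[(2R)-3-methyl-2-(3-methylbut-2-en-1-yl)-3-[(trimethylsilyl)oxy]butyl]cyclohexa-2,4-dien-1-one
Conditions: 13 (1.1 equiv), CsOH·H2O (1.5 equiv), N-(9-anthracenylmethyl)cinchonidinium bromide (10 mol %), toluene/CH2Cl2 (7:3), −50 °C
Reagents that add atoms: none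
Why: phase-transfer alkylative dearomatization (SN2 at a ring carbon of the phenoxide); the electron-rich alkyl-bearing C5 reacts in preference to the chlorine-bearing C3 and the acyl-bearing C1, and the chiral ammonium ion pair exposes one face of the flat ring so that the quaternary C5 forms as the 6S isomer (catalyst control).

Step 8
Reactants: 14 (6S)-4-benzoyl-2-chloro-6-geranyl-3,5-dihydroxy-6-[(2R)-side chain]cyclohexa-2,4-dien-1-one; 15 prenyl bromide
Product: 16 (4S)-2-benzoyl-6-chloro-4-[(2E)-3,7-dimethylocta-2,6-dien-1-yl]-3-hydroxy-6-(3-methylbut-2-en-1-yl)-4-[(2R)-3-methyl-2-(3-methylbut-2-en-1-yl)-3-[(trimethylsilyl)oxy]butyl]cyclohex-2-ene-1,5-dione (both C6 epimers)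
Conditions: 15 (1.5 equiv), DBU (1.2 equiv), THF, 0 °C
Reagents that add atoms: none
Why: C-alkylation of the chloro-β-diketone enolate, the only ring carbon still nucleophilic (C1 carries the acyl group, C5 is quaternary); the new C(Cl)(prenyl) centre forms as both epimers, which is harmless because it becomes a planar radical in step 10.

Step 9
Reactants: 16 (4S)-2-benzoyl-6-chloro-4-geranyl-3-hydroxy-6-prenyl-4-[(2R)-side chain]cyclohex-2-ene-1,5-dione
Product: 18 (1S,5S,7R)-1-benzoyl-3-chloro-5-[(2E)-3,7-dimethylocta-2,6-dien-1-yl]-8,8-dimethyl-3,7-bis(3-methylbut-2-en-1-yl)bicyclo[3.3.1]nonane-2,4,9-trione (7-prenyl endo; both C3 epimers), via tertiary alcohol 17 (not isolated)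
Conditions: HCO2H/CH2Cl2 (1:1), 0 °C → rt
Reagents that add atoms: none
Why: biomimetic cationic cyclization (SN1 C-alkylation of the triketone enol); acid removes the silyl group and ionises the tertiary alcohol, any O-alkylated enol ether re-ionises, and with C3 quaternary only C1 can form the C1–C8 bond, so the fixed C5/C7 pair dictates C1 and places the C7 prenyl group endo through a boat-like closure.

Step 10
Reactants: 18 (1S,5S,7R)-1-benzoyl-3-chloro-5-geranyl-8,8-dimethyl-3,7-diprenylbicyclo[3.3.1]nonane-2,4,9-trione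
Product: 19 CNP0155129.1
Conditions: (Me3Si)3SiH (1.3 equiv) and AIBN (0.2 equiv) added over 6 h, PhH (5 mM), 80 °C
Reagents that add atoms: none
Why: radical cascade (chlorine abstraction, 7-exo-trig, 5-exo-trig, hydrogen transfer); the planar C3 radical can only add to the CH carbon of the endo C7 prenyl group inside the cage, with the two-carbon tether twisted away from the C8 methyl groups and the CMe2 end pointing outward (sets C3 and the ring-fusion CH), and the tertiary radical then closes on the C3 prenyl group through a chair transition state that puts the isopropyl-bearing carbon trans to the bridge CH2 before the last radical takes H from the silane.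

**Compound list**

1 | 3-methylbut-2-en-1-ol (prenol) | CC(C)=CCO | starting material
2 | [(2S)-3,3-dimethyloxiran-2-yl]methanol | OC[C@@H]1OC1(C)C | intermediate
3 | allylmagnesium bromide | C=CC[Mg]Br | starting material
4 | (2R)-3-methyl-2-(prop-2-en-1-yl)butane-1,3-diol | OC[C@@H](CC=C)C(C)(C)O | intermediate
5 | 2-methylbut-2-ene | CC=C(C)C | starting material
6 | (2R)-3-methyl-2-(3-methylbut-2-en-1-yl)butane-1,3-diol | OC[C@@H](CC=C(C)C)C(C)(C)O | intermediate
7 | bis(trimethylsilyl) ether of 6 (same R centre) | C[Si](C)(C)OC[C@@H](CC=C(C)C)C(C)(C)O[Si](C)(C)C | intermediate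
8 | (2R)-3-methyl-2-(3-methylbut-2-en-1-yl)-3-[(trimethylsilyl)oxy]butan-1-ol | OC[C@@H](CC=C(C)C)C(C)(C)O[Si](C)(C)C | intermediate
9 | (2,4,6-trihydroxyphenyl)(phenyl)methanone | O=C(c1ccccc1)c1c(O)cc(O)cc1O | starting material
10 | (3-chloro-2,4,6-trihydroxyphenyl)(phenyl)methanone | O=C(c1ccccc1)c1c(O)c(Cl)c(O)cc1O | intermediate
11 | (2R)-3-methyl-2-(3-methylbut-2-en-1-yl)-3-[(trimethylsilyl)oxy]butyl trifluoromethanesulfonate | O=S(=O)(OC[C@@H](CC=C(C)C)C(C)(C)O[Si](C)(C)C)C(F)(F)F | intermediate
12 | {3-chloro-2,4,6-trihydroxy-5-[(2R)-3-methyl-2-(3-methylbut-2-en-1-yl)-3-[(trimethylsilyl)oxy]butyl]phenyl}(phenyl)methanone | O=C(c1ccccc1)c1c(O)c(Cl)c(O)c(C[C@@H](CC=C(C)C)C(C)(C)O[Si](C)(C)C)c1O | intermediate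
13 | geranyl bromide, (2E)-1-bromo-3,7-dimethylocta-2,6-diene | CC(C)=CCC/C(C)=C/CBr | starting material
14 | (6S)-4-benzoyl-2-chloro-6-[(2E)-3,7-dimethylocta-2,6-dien-1-yl]-3,5-dihydroxy-6-[(2R)-3-methyl-2-(3-methylbut-2-en-1-yl)-3-[(trimethylsilyl)oxy]butyl]cyclohexa-2,4-dien-1-one (one enol tautomer drawn) | CC(C)=CCC/C(C)=C/C[C@@]1(C[C@@H](CC=C(C)C)C(C)(C)O[Si](C)(C)C)C(=O)C(Cl)=C(O)C(C(=O)c2ccccc2)=C1O | intermediate
15 | prenyl bromide, 1-bromo-3-methylbut-2-ene | CC(C)=CCBr | starting material
16 | (4S)-2-benzoyl-6-chloro-4-[(2E)-3,7-dimethylocta-2,6-dien-1-yl]-3-hydroxy-6-(3-methylbut-2-en-1-yl)-4-[(2R)-3-methyl-2-(3-methylbut-2-en-1-yl)-3-[(trimethylsilyl)oxy]butyl]cyclohex-2-ene-1,5-dione, both C6 epimers (C6 left open in the SMILES) | CC(C)=CCC/C(C)=C/C[C@@]1(C[C@@H](CC=C(C)C)C(C)(C)O[Si](C)(C)C)C(=O)C(Cl)(CC=C(C)C)C(=O)C(C(=O)c2ccccc2)=C1O | intermediate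
17 | (4S)-2-benzoyl-6-chloro-4-[(2E)-3,7-dimethylocta-2,6-dien-1-yl]-3-hydroxy-4-[(2R)-3-hydroxy-3-methyl-2-(3-methylbut-2-en-1-yl)butyl]-6-(3-methylbut-2-en-1-yl)cyclohex-2-ene-1,5-dione, both C6 epimers | CC(C)=CCC/C(C)=C/C[C@@]1(C[C@@H](CC=C(C)C)C(C)(C)O)C(=O)C(Cl)(CC=C(C)C)C(=O)C(C(=O)c2ccccc2)=C1O | intermediate
18 | (1S,5S,7R)-1-benzoyl-3-chloro-5-[(2E)-3,7-dimethylocta-2,6-dien-1-yl]-8,8-dimethyl-3,7-bis(3-methylbut-2-en-1-yl)bicyclo[3.3.1]nonane-2,4,9-trione, 7-prenyl endo, both C3 epimers (C3 left open in the SMILES) | CC(C)=CCC/C(C)=C/C[C@@]12C[C@@H](CC=C(C)C)C(C)(C)[C@](C(=O)c3ccccc3)(C2=O)C(=O)C(Cl)(CC=C(C)C)C1=O | intermediate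
19 | CNP0155129.1, (1R,3S,5R,7R,9R,11S)-11-benzoyl-1-[(2E)-3,7-dimethylocta-2,6-dien-1-yl]-6,6,10,10-tetramethyl-5-(propan-2-yl)tetracyclo[7.3.1.1^{3,11}.0^{3,7}]tetradecane-2,12,14-trione | CC(C)=CCC/C(C)=C/C[C@@]12C[C@H]3C[C@@H]4C(C)(C)[C@@H](C(C)C)C[C@]4(C1=O)C(=O)[C@@](C(=O)c1ccccc1)(C2=O)C3(C)C | target

**Step count and risk**

Total steps: 10. Longest linear sequence: 9 (steps 1–4, then 6–10).

The three steps most likely to fail:

Step 6. The hindered, β-branched triflate may alkylate oxygen instead of carbon. The fallback sets out from 10 and returns at 14 by swapping the order of the two alkylations at C5. Compound 10 is C-geranylated at its free ring CH with 13 (DBU, THF, 0 °C) to give (3-chloro-5-[(2E)-3,7-dimethylocta-2,6-dien-1-yl]-2,4,6-trihydroxyphenyl)(phenyl)methanone F1. The lithium phenoxide of F1 (LiN(SiMe3)2, THF) is then alkylated at the geranyl-bearing carbon with triflate 11. Without catalyst control this alkylative dearomatization gives 14 together with its C6 epimer, the (6R)-dienone F2; the two are separated by preparative HPLC and 14 goes on to step 8.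

Step 9. The cation may be captured at oxygen, or the alkenes may be protonated, and the endo closure needs a boat-like transition state. The fallback sets out from 16 and returns at 18 by making the O-cyclised compound on purpose and rearranging it. p-TsOH·H2O (5 mol %) in CH2Cl2 at 0 °C converts 16 into the cyclic enol ether (3R,4aS)-8-benzoyl-6-chloro-4a-[(2E)-3,7-dimethylocta-2,6-dien-1-yl]-2,2-dimethyl-3,6-bis(3-methylbut-2-en-1-yl)-3,4-dihydro-2H-chromene-5,7(4aH,6H)-dione F3, which is isolated. BF3·OEt2 in CH2Cl2 at −40 °C then ionises its tertiary C–O bond in a tight ion pair, which collapses at C1 (1,3 O-to-C shift) to 18.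

Step 10. The C3 radical may be reduced before it cyclises, and the face selectivity at the ring-fusion CH is the least secure stereochemical element of the route. The fallback sets out from 18 and returns at 19 by generating the radical oxidatively. Zn dust in AcOH removes the chlorine to give the enolised 1-benzoyl-5-geranyl-8,8-dimethyl-3,7-diprenylbicyclo[3.3.1]nonane-2,4,9-trione F4; this is also the product of premature reduction in step 10, so the two can be pooled. Mn(OAc)3·2H2O (2.2 equiv) and Cu(OAc)2·H2O (1 equiv) in AcOH then run the same 7-exo/5-exo cascade, which ends by copper-mediated elimination to the isopropenyl cage F5. Hydrogenation with RhCl(PPh3)3 (10 mol %) under H2 (1 atm) in PhH reduces only the 1,1-disubstituted alkene, leaves the two trisubstituted geranyl alkenes, and gives 19. This fallback does not change the face selectivity of the first ring closure.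

**Further compounds**

F1 | step 6 | (3-chloro-5-[(2E)-3,7-dimethylocta-2,6-dien-1-yl]-2,4,6-trihydroxyphenyl)(phenyl)methanone | O=C(c1ccccc1)c1c(O)c(Cl)c(O)c(C/C=C(\C)CCC=C(C)C)c1O
F2 | step 6 | (6R)-4-benzoyl-2-chloro-6-[(2E)-3,7-dimethylocta-2,6-dien-1-yl]-3,5-dihydroxy-6-[(2R)-3-methyl-2-(3-methylbut-2-en-1-yl)-3-[(trimethylsilyl)oxy]butyl]cyclohexa-2,4-dien-1-one (C6 epimer of 14) | CC(C)=CCC/C(C)=C/C[C@]1(C[C@@H](CC=C(C)C)C(C)(C)O[Si](C)(C)C)C(=O)C(Cl)=C(O)C(C(=O)c2ccccc2)=C1O
F3 | step 9 | (3R,4aS)-8-benzoyl-6-chloro-4a-[(2E)-3,7-dimethylocta-2,6-dien-1-yl]-2,2-dimethyl-3,6-bis(3-methylbut-2-en-1-yl)-3,4-dihydro-2H-chromene-5,7(4aH,6H)-dione (both C6 epimers) | CC(C)=CCC/C(C)=C/C[C@]12C[C@@H](CC=C(C)C)C(C)(C)OC1=C(C(=O)c3ccccc3)C(=O)C(Cl)(CC=C(C)C)C2=O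
F4 | step 10 | 1-benzoyl-5-[(2E)-3,7-dimethylocta-2,6-dien-1-yl]-4-hydroxy-8,8-dimethyl-3,7-bis(3-methylbut-2-en-1-yl)bicyclo[3.3.1]non-3-ene-2,9-dione (enol form; C1, C5 and C7 configured as in 18) | CC(C)=CCC/C(C)=C/C[C@@]12C[C@@H](CC=C(C)C)C(C)(C)[C@](C(=O)c3ccccc3)(C2=O)C(=O)C(CC=C(C)C)=C1O
F5 | step 10 | 5-(prop-1-en-2-yl) analogue of 19 (isopropenyl in place of isopropyl, all centres as in 19) | CC(C)=CCC/C(C)=C/C[C@@]12C[C@H]3C[C@@H]4C(C)(C)[C@@H](C(C)=C)C[C@]4(C1=O)C(=O)[C@@](C(=O)c1ccccc1)(C2=O)C3(C)C
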